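# Proposed total synthesis of arteminorin C (13)

## Analysis of the target

Arteminorin C 13 is a 3,3'-bicoumarin: two 2H-chromen-2-one units, each a benzene ring fused to a pyranone ring, joined by the single bond C3–C3'. The unprimed half is 7-hydroxy-6,8-dimethoxycoumarin and the primed half is 6,7-dihydroxycoumarin. There is no stereocentre, and the C3–C3' axis is flanked only by a carbonyl group and a hydrogen on each side, so no stable atropisomer is expected. Geometry matters only in that each C3=C4 bond must hold the aryl carbon C4a cis to the carbonyl carbon C2. The sensitive groups are the free catechol at C6'/C7' and the phenol at C7 (easily oxidised in base and air), the two aryl-ester lactones (opened by hydroxide), and the methyl ethers at C6 and C8, which must survive whatever frees the three hydroxyl groups. The difficulty is that the molecule is an unsymmetrical dimer: two different, densely oxygenated coumarins, with five oxygen substituents in a fixed pattern of three free and two methylated, are joined at C3. Building each half separately would mean putting an oxygen at C8a of each arene and then cross-coupling two electron-poor positions. The strategy rests on the chain C4=C3(–C2)–C3'(–C2')=C4', which is a 2,3-dibenzylidenesuccinate. Without the bonds O1–C8a and O1'–C8a', the aryl rings become a 4-hydroxy-3,5-dimethoxyphenyl group and a 3,4-dihydroxyphenyl group, the substitution patterns of syringaldehyde 1 and 3,4-dihydroxybenzaldehyde 7. The first ring has two identical open ortho positions, either of which can become C8a. In the second ring the open position para to the 3-oxygen becomes C8a'. The whole carbon skeleton is therefore the diacid 10, made from 1, 7 and diethyl succinate 4, and only two aryl C–O bonds are missing.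

## Retrosynthetic reasoning

**13 ⇒ 12 (three O–CH2Ph bonds).** The three hydroxyl groups of 13 are carried as benzyl ethers in 12. Benzyl ethers survive alkoxide and hydroxide, keep both arenes electron-rich for the oxidation, and can be distinguished from the two methyl ethers at the end. The forward step must remove three benzyl groups without touching the methyl ethers, the lactones or the C3=C4 bonds. A low-temperature Lewis-acid cleavage in the presence of a cation scavenger does this in one operation.

**12 ⇒ 10, through 11 (O1–C8a and O1'–C8a').** These two C–O bonds are cut because doing so leaves every C–C bond in place. The problem of the unsymmetrical C3–C3' union is thereby moved to an open-chain diacid, where it becomes two ordinary condensations. Cutting C3–C3' instead would require two separately built coumarins, each with its own C8a oxygen, and a hetero-coupling. The gain is that neither arene needs an oxygen at the future C8a, so the rings of 1 and 7 can be used as bought. The forward reaction has three tasks.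
- It must bring each aryl group cis to the carboxyl group on its own alkene; in 10 each is trans.
- It must replace one ortho C–H on each ring by a carboxyl oxygen, a net loss of four hydrogens.
- It must choose C6 over C2 on the 3,4-bis(benzyloxy)phenyl ring; the other ring is symmetric.

It runs once on each half, through the monolactone 11.

**10 ⇒ 6 + 8, through 9 (C3'=C4').** The benzylidene double bond of the primed half is cut back to the CH2 group of diester 6 and the aldehyde carbon of 8. That CH2 is the only enolisable position of 6. A Stobbe condensation ends in a carboxylate (half-ester 9), and hydrolysis of the remaining ester in the same flask gives 10.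

**6 ⇒ 5 ⇒ 3 + 4 (C3=C4).** The first benzylidene bond comes from a Stobbe condensation of aldehyde 3 with diethyl succinate 4, which gives half-ester 5. The acid of 5 must be re-esterified to 6, because the second condensation needs an ester enolate next to the CH2 group and not a carboxylate.

**3 ⇒ 1 + 2 and 8 ⇒ 7 + 2 (O–benzyl bonds).** Both aldehydes are the O-benzyl ethers of purchasable phenolic aldehydes, made with benzyl bromide 2. The precursor 10 is thus reached in five operations of standard chemistry, and the risk of the route sits in the lactonisation.

## Alternatives that were turned down

**Alternative 1:** The primed pyranone ring is taken apart completely, at C4a'–C4', C8a'–O1', C3'=C4' and O1'–C2'. The pieces are a symmetric aryne (4,5-methylenedioxybenzyne, released by fluoride from silyl triflate A2), the formyl carbon of a formamide (C4'), and the acetate arm of the preformed unprimed coumarin A3 (C3' and C2').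
- *Forward key step:* the aryne adds across the formamide C=O bond, the strained adduct opens to an ortho-quinone-methide-like species, the ester enolate of A3 adds at the future C4', and loss of the amine with lactonisation gives A1.
- *For it:* the aryne is symmetric, so there is no question of which ortho carbon of the catechol ring receives oxygen. Four bonds and a ring form in one convergent step. The reaction class is established for 1,3-dicarbonyl carbon acids, so its precedent is closer than that of the chosen key step.
- *Against it:* A3 is a singly activated ester, far less acidic than the usual partners. Its coumarin ring is an aryl ester and a Michael acceptor, exposed to fluoride, to the enolate and to the amine set free. A3 must be built from a salicylaldehyde that already carries the C8a oxygen, and A2 is itself a multistep reagent. The catechol emerges as a methylenedioxy acetal, and its Lewis-acid cleavage beside two methyl ethers flanking a third oxygen is a poorly selective deprotection.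
- *Comparison:* this alternative is stronger on precedent and on regiochemistry in the primed ring. It is weaker in step count (about five steps to A3, about three to A2, the key step and two unmasking steps) and in the end game. In its place the chosen strategy installs both lactone oxygens in one step on arenes bought with the right oxygen pattern, and uses benzyl ethers that come off without endangering methyl ethers.

**Alternative 2:** O1 and O1' are treated as oxygen atoms inserted into the C1–C7a and C1'–C7a' bonds of the 2,2'-biindan-1-one A4, and both C3=C4 double bonds are taken down to single bonds.
- *Forward key step:* a peracid under strong acid adds to each ketone and the electron-rich aryl carbon migrates to oxygen (Baeyer–Villiger). Both cyclopentanones expand to six-membered aryl lactones, giving A5 as a diastereomer mixture. A twofold dehydrogenation and the debenzylation would follow.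
- *For it:* every step belongs to a documented reaction class, which the chosen key step cannot claim. Both migrating aryl carbons are ortho or para to oxygen donors, so the right group should migrate. The position of each lactone oxygen is fixed beforehand by the Friedel–Crafts closure that makes each indanone, so no site selection is left to the key step.
- *Against it:* the oxidation level is wrong by four hydrogens, and dehydrogenating two enolisable aryl esters invites ring opening. A4 needs two different indanones and an unsymmetrical enolate coupling that also gives homo-dimers and diastereomers. The peracid meets three benzyl ethers and two very electron-rich arenes, and migration of the secondary alkyl carbon C2 can compete in either ring.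
- *Comparison:* safer step by step, but roughly twice as long, and it forms the aryl C–O bonds at an oxidation state that must then be corrected. The chosen route forms the same two bonds directly at the coumarin oxidation level.

**Alternative 3:** The tetraoxygenated benzene ring of the unprimed half is built rather than bought. C4a–C8a and O1–C2 are cut, leading back to cyclobutenone A6, made from a squaric ester. A6 carries three methoxy groups and a dienyl chain that ends in an ester and the finished primed coumarin.
- *Forward key step:* heating opens the four-membered ring to a dienylketene, and a six-electron electrocyclisation forms C4a–C8a. Tautomerisation gives a phenol whose oxygen sits at C8a, and this phenol attacks the cis ester to close the pyranone ring, giving A7.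
- *For it:* the step is thermal, needs no reagent, and is regiochemically unambiguous, since every oxygen of the new ring is placed by construction. The ring-opening and electrocyclisation cascade of 4-alkenylcyclobutenones is well precedented for oxygenated phenols. On both points it is stronger than the chosen key step.
- *Against it:* it spends its key step on the one ring that 1 supplies ready-made. The methoxy groups of A7 at C6, C7 and C8 are not differentiated, so the central one must later be cleaved selectively between two others. A6 needs a stereodefined dienyl chain on a quaternary carbon and a separately made primed coumarin with its own C8a' oxygen. Heating such a polyene also opens other pericyclic channels.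
- *Comparison:* this is the longest of the routes. The chosen strategy gives up regiochemical certainty on one ring but starts from arenes that already carry the right oxygens in the right state of protection.

Key step: step 6

Remark: 11 is drawn with the syringaldehyde-derived half lactonised first; if the other half closes first, the isomeric monolactone leads to the same product 12. The alkene geometry of 10 is drawn E,E as the Stobbe sequence should deliver it, but step 6 does not depend on it.

## Route

Step 1
Reactants: 1 syringaldehyde; 2 benzyl bromide
Product: 3 O-benzylsyringaldehyde [4-(benzyloxy)-3,5-dimethoxybenzaldehyde]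
Conditions: BnBr (1.1 equiv), K2CO3, DMF, 60 °C
Reagents that add atoms: benzyl bromide 2, BrCc1ccccc1
Why: Williamson etherification; the phenoxide of 1, although flanked by two methoxy groups, should be alkylated cleanly by the unhindered benzylic bromide, and the non-enolisable aldehyde is inert to carbonate.

Step 2
Reactants: 3 O-benzylsyringaldehyde; 4 diethyl succinate
Product: 5 (E)-4-[4-(benzyloxy)-3,5-dimethoxyphenyl]-3-(ethoxycarbonyl)but-3-enoic acid
Conditions: NaOEt (2 equiv), 4 (1.5 equiv), EtOH, reflux; then aq. HCl
Reagents that add atoms: none
Why: Stobbe condensation; the succinate enolate adds to the non-enolisable aldehyde and the irreversible formation of a carboxylate salt drives the condensation to the half-ester. The alkene should form with the aryl group trans to the conjugated ester (E), as is usual for Stobbe half-esters, and the acid can be purified by acid–base extraction.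

Step 3
Reactants: 5 Stobbe half-ester
Product: 6 diethyl (E)-2-[4-(benzyloxy)-3,5-dimethoxybenzylidene]succinate
Conditions: EtI (1.5 equiv), K2CO3, DMF, rt
Reagents that add atoms: ethyl iodide, CCI
Why: SN2 O-alkylation of the carboxylate restores the diester needed for a second enolisation; the mild, non-acidic conditions should leave the position and E geometry of the double bond and the benzyl ether untouched.

Step 4
Reactants: 7 3,4-dihydroxybenzaldehyde; 2 benzyl bromide
Product: 8 3,4-bis(benzyloxy)benzaldehyde
Conditions: BnBr (2.3 equiv), K2CO3, DMF, 60 °C
Reagents that add atoms: benzyl bromide 2, BrCc1ccccc1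
Why: Twofold Williamson etherification of the catechol; both phenoxides are unhindered and the aldehyde is not affected.

Step 5
Reactants: 6 diethyl arylidenesuccinate; 8 3,4-bis(benzyloxy)benzaldehyde
Product: 10 (2E,3E)-2-[4-(benzyloxy)-3,5-dimethoxybenzylidene]-3-[3,4-bis(benzyloxy)benzylidene]succinic acid, via monoethyl ester 9 (not isolated)
Conditions: NaOEt (2 equiv), EtOH, reflux; then 2 M aq. NaOH, reflux; then aq. HCl
Reagents that add atoms: water (as aqueous NaOH), O
Why: Second Stobbe condensation; the CH2 group of 6 is its only enolisable position, its enolate adds to 8, and the condensation again ends in a carboxylate (half-ester 9), which hydroxide saponifies in the same flask to diacid 10. The new alkene should again carry its aryl group trans to its own carboxyl carbon, and minor geometric isomers are tolerable because step 6 equilibrates alkene geometry.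

Step 6
Reactants: 10 dibenzylidenesuccinic acid
Product: 12 tri-O-benzyl arteminorin C [7-(benzyloxy)-6',7'-bis(benzyloxy)-6,8-dimethoxy-3,3'-bicoumarin], via monolactone acid 11 (not isolated)
Conditions: riboflavin 2',3',4',5'-tetraacetate (10 mol %), O2 (1 atm), blue LEDs (ca. 400–450 nm), MeCN/MeOH 1:1, ca. 5 mM, rt
Reagents that add atoms: none
Why: Proposed new method: the excited flavin should first act as a triplet sensitiser that scrambles the geometry of both trisubstituted alkenes, so that part of the material always has an aryl group cis to the carboxyl group on its own alkene, and then as a one-electron oxidant that turns that alkoxy-rich styrene into its radical cation. The neighbouring carboxyl oxygen adds to the ortho carbon of the oxidised ring (C8a in one half, C8a' in the other), and a second oxidation with loss of the ortho proton restores the arene; O2 returns the reduced flavin to its oxidised form and ends as H2O2. Both pyranone rings close in the same mode, a six-membered O–C closure onto an sp2 carbon that counts as 6-exo-trig against the C8a–C8 (C8a'–C8') bond of the oxidised arene, giving first monolactone acid 11 and then 12. The closest known reaction types are the flavin-photocatalysed isomerisation and oxidative cyclisation of beta-substituted cinnamic acids to coumarins and the photocatalytic dehydrogenative lactonisation of biaryl-2-carboxylic acids; untested is the twofold use on a 2,3-dibenzylidenesuccinic acid, whose acrylic acid units are alpha-substituted and beta-unsubstituted. No stereocentre is formed, and the alkene geometry of 10 does not matter, because all geometric isomers interconvert under sensitisation and are drained through the cis-aryl/carboxyl form, the only one that can lactonise. Site selectivity is needed only on the 3,4-bis(benzyloxy)phenyl ring, where C6, para to the 3-oxygen and unhindered, should be attacked in preference to C2, which is wedged between the side chain and the 3-benzyloxy group; the other ring offers two identical ortho positions, each ortho to one methoxy group and para to the other. Chemoselectivity against the main rival, cyclisation of the diene onto an arene to an aryldihydronaphthalene, rests on the strongly twisted diene of 10 and on the fact that after the first lactonisation one styrene arm is locked into a coumarin and can no longer take part.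

Step 7
Reactants: 12 tri-O-benzyl arteminorin C
Product: 13 arteminorin C
Conditions: BCl3 (1 M in CH2Cl2, 9 equiv), pentamethylbenzene (9 equiv), CH2Cl2, −78 °C; then MeOH, then H2O
Reagents that add atoms: none
Why: Lewis-acid-mediated debenzylation; BCl3 activates the benzylic ether oxygens and pentamethylbenzene captures the benzyl cations by Friedel–Crafts alkylation, which should prevent C-benzylation of the electron-rich product. At −78 °C the aryl methyl ethers and both lactones are expected to stay intact, and the aqueous quench hydrolyses the aryl borates to the free phenols.

## Compound list

1 | syringaldehyde (4-hydroxy-3,5-dimethoxybenzaldehyde) | COc1cc(C=O)cc(OC)c1O | starting material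
2 | benzyl bromide | BrCc1ccccc1 | starting material
3 | O-benzylsyringaldehyde, 4-(benzyloxy)-3,5-dimethoxybenzaldehyde | COc1cc(C=O)cc(OC)c1OCc1ccccc1 | intermediate
4 | diethyl succinate | CCOC(=O)CCC(=O)OCC | starting material
5 | (E)-4-[4-(benzyloxy)-3,5-dimethoxyphenyl]-3-(ethoxycarbonyl)but-3-enoic acid | COc1cc(/C=C(/C(=O)OCC)CC(=O)O)cc(OC)c1OCc1ccccc1 | intermediate
6 | diethyl (E)-2-[4-(benzyloxy)-3,5-dimethoxybenzylidene]succinate | COc1cc(/C=C(/C(=O)OCC)CC(=O)OCC)cc(OC)c1OCc1ccccc1 | intermediate
7 | 3,4-dihydroxybenzaldehyde | O=Cc1ccc(O)c(O)c1 | starting material
8 | 3,4-bis(benzyloxy)benzaldehyde | O=Cc1ccc(OCc2ccccc2)c(OCc2ccccc2)c1 | intermediate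
9 | (2E,3E)-2-[4-(benzyloxy)-3,5-dimethoxybenzylidene]-3-[3,4-bis(benzyloxy)benzylidene]-4-ethoxy-4-oxobutanoic acid (monoethyl ester, ester on the carbon bearing the bis(benzyloxy)benzylidene group; not isolated) | COc1cc(/C=C(/C(=O)O)\C(C(=O)OCC)=C/c2ccc(OCc3ccccc3)c(OCc3ccccc3)c2)cc(OC)c1OCc1ccccc1 | intermediate
10 | (2E,3E)-2-[4-(benzyloxy)-3,5-dimethoxybenzylidene]-3-[3,4-bis(benzyloxy)benzylidene]succinic acid | COc1cc(/C=C(/C(=O)O)\C(C(=O)O)=C/c2ccc(OCc3ccccc3)c(OCc3ccccc3)c2)cc(OC)c1OCc1ccccc1 | intermediate
11 | (Z)-3-[3,4-bis(benzyloxy)phenyl]-2-[7-(benzyloxy)-6,8-dimethoxy-2-oxo-2H-chromen-3-yl]prop-2-enoic acid (monolactone acid; not isolated) | COc1cc2cc(/C(C(=O)O)=C/c3ccc(OCc4ccccc4)c(OCc4ccccc4)c3)c(=O)oc2c(OC)c1OCc1ccccc1 | intermediate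
12 | tri-O-benzyl arteminorin C, 7-(benzyloxy)-6',7'-bis(benzyloxy)-6,8-dimethoxy-2H,2'H-[3,3'-bichromene]-2,2'-dione | COc1cc2cc(-c3cc4cc(OCc5ccccc5)c(OCc5ccccc5)cc4oc3=O)c(=O)oc2c(OC)c1OCc1ccccc1 | intermediate
13 | arteminorin C, 6',7,7'-trihydroxy-6,8-dimethoxy-2H,2'H-[3,3'-bichromene]-2,2'-dione | COc1cc2cc(-c3cc4cc(O)c(O)cc4oc3=O)c(=O)oc2c(OC)c1O | target

## Step count and least certain steps

Total step count: 7. Longest linear sequence: 6 steps (steps 1, 2, 3, 5, 6, 7); step 4 is a one-step side branch.

**Step 6 (key step, proposed new method).** Several things may go wrong.
- The oxidised or excited diene may cyclise onto an arene (aryldihydronaphthalene formation) faster than the carboxyl oxygen adds.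
- The styrene C=C bonds may be cleaved by singlet oxygen, which the flavin also generates.
- The reaction may stall after the first lactonisation, because the remaining acrylic acid is then conjugated to an electron-poor coumarin and is harder to oxidise.
- Attack may occur partly at the crowded C2 of the bis(benzyloxy)phenyl ring.
- Benzyl groups may be lost by fragmentation of the aryl ether radical cations.

The fallback uses known chemistry and introduces the lactone oxygens before the condensations. It sets out from aldehydes 3 and 8 and comes back to the route at 12. Bromination of 3 with N-bromosuccinimide in MeCN (only one kind of open position) should give 4-(benzyloxy)-2-bromo-3,5-dimethoxybenzaldehyde F1. Ullmann-type hydroxylation (CuI, 8-hydroxyquinoline, KOH, DMSO/H2O, 100 °C) then gives 4-(benzyloxy)-2-hydroxy-3,5-dimethoxybenzaldehyde F2. A Perkin condensation of F2 with succinic anhydride (Et3N, 130 °C) gives 2-[7-(benzyloxy)-6,8-dimethoxy-2-oxo-2H-chromen-3-yl]acetic acid F3. In the same way 8 is brominated para to its 3-benzyloxy group to 4,5-bis(benzyloxy)-2-bromobenzaldehyde F4 and hydroxylated to 4,5-bis(benzyloxy)-2-hydroxybenzaldehyde F5. A Perkin–Oglialoro condensation of F3 with F5 (Ac2O, Et3N, 120 °C) acylates the phenol, closes the second pyranone ring by intramolecular aldol condensation and gives 12. This costs six operations in place of steps 2, 3, 5 and 6.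

**Step 5 (second Stobbe condensation and saponification).** The enolate of 6 is a hindered, delocalised anion. The condensation may be slow and incomplete, with base-induced migration of the double bond of 6 and Cannizzaro-type consumption of 8 as competing processes. The fallback replaces the equilibrating condensation by a directed aldol addition and a separate elimination. It sets out from 6 and 8 and comes back at 10. Deprotonation of 6 with LiN(i-Pr)2 in THF at −78 °C and addition of 8 gives diethyl (E)-2-[4-(benzyloxy)-3,5-dimethoxybenzylidene]-3-{[3,4-bis(benzyloxy)phenyl](hydroxy)methyl}succinate F6 as a diastereomer mixture. Acetylation and base-induced elimination (Ac2O, Et3N, 4-dimethylaminopyridine, then DBU) gives diethyl (2E,3E)-2-[4-(benzyloxy)-3,5-dimethoxybenzylidene]-3-[3,4-bis(benzyloxy)benzylidene]succinate F7. Saponification (LiOH, THF/MeOH/H2O, 60 °C) gives 10.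

**Step 7 (debenzylation).** Over-reaction is the main danger: once the C7 oxygen is freed as an aryloxyborane, a flanking methyl ether at C6 or C8 may be cleaved as well. Cleavage may also stay incomplete if partly deprotected borates precipitate at −78 °C. The fallback changes from Lewis-acidic to reductive cleavage. It sets out from 12 and comes back at 13: hydrogenolysis over Pd/C under H2 (1 atm) in THF/EtOAc at rt, where O-benzyl cleavage should be much faster than reduction of the trisubstituted, aryl-conjugated C3=C4 bonds. It makes no new compound (F0).

**Step 2 (first Stobbe condensation).** Self-condensation of 4 and Cannizzaro-type loss of the electron-rich aldehyde 3 may lower conversion, and some Z half-ester may form. The fallback replaces the condensation by an olefination. It sets out from 3 and comes back at 6, bypassing 5 and step 3: Horner–Wadsworth–Emmons reaction of 3 with triethyl phosphonosuccinate (NaH, THF, 0 °C to rt) should give the E diester 6 directly. It makes no new compound (F0).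

## Further compounds

F1 | step 6 | 4-(benzyloxy)-2-bromo-3,5-dimethoxybenzaldehyde | COc1cc(C=O)c(Br)c(OC)c1OCc1ccccc1
F2 | step 6 | 4-(benzyloxy)-2-hydroxy-3,5-dimethoxybenzaldehyde | COc1cc(C=O)c(O)c(OC)c1OCc1ccccc1
F3 | step 6 | 2-[7-(benzyloxy)-6,8-dimethoxy-2-oxo-2H-chromen-3-yl]acetic acid | COc1cc2cc(CC(=O)O)c(=O)oc2c(OC)c1OCc1ccccc1
F4 | step 6 | 4,5-bis(benzyloxy)-2-bromobenzaldehyde | O=Cc1cc(OCc2ccccc2)c(OCc2ccccc2)cc1Br
F5 | step 6 | 4,5-bis(benzyloxy)-2-hydroxybenzaldehyde | O=Cc1cc(OCc2ccccc2)c(OCc2ccccc2)cc1O
F6 | step 5 | diethyl (E)-2-[4-(benzyloxy)-3,5-dimethoxybenzylidene]-3-{[3,4-bis(benzyloxy)phenyl](hydroxy)methyl}succinate (mixture of diastereomers) | COc1cc(/C=C(/C(=O)OCC)C(C(=O)OCC)C(O)c2ccc(OCc3ccccc3)c(OCc3ccccc3)c2)cc(OC)c1OCc1ccccc1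
F7 | step 5 | diethyl (2E,3E)-2-[4-(benzyloxy)-3,5-dimethoxybenzylidene]-3-[3,4-bis(benzyloxy)benzylidene]succinate | COc1cc(/C=C(/C(=O)OCC)\C(C(=O)OCC)=C/c2ccc(OCc3ccccc3)c(OCc3ccccc3)c2)cc(OC)c1OCc1ccccc1
F0 | step 7 | none | none
F0 | step 2 | none | none
A1 | alternative 1 | 7-O-benzyl-6',7'-O-methylene arteminorin C | COc1cc2cc(-c3cc4cc5OCOc5cc4oc3=O)c(=O)oc2c(OC)c1OCc1ccccc1
A2 | alternative 1 | 6-(trimethylsilyl)-1,3-benzodioxol-5-yl trifluoromethanesulfonate | C[Si](C)(C)c1cc2OCOc2cc1OS(=O)(=O)C(F)(F)F
A3 | alternative 1 | ethyl 2-[7-(benzyloxy)-6,8-dimethoxy-2-oxo-2H-chromen-3-yl]acetate | CCOC(=O)Cc1cc2cc(OC)c(OCc3ccccc3)c(OC)c2oc1=O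
A4 | alternative 2 | 6-(benzyloxy)-5',6'-bis(benzyloxy)-5,7-dimethoxy-2,2'-biindan-1,1'-dione (mixture of diastereomers) | COc1cc2CC(C3Cc4cc(OCc5ccccc5)c(OCc5ccccc5)cc4C3=O)C(=O)c2c(OC)c1OCc1ccccc1
A5 | alternative 2 | tri-O-benzyl 3,4,3',4'-tetrahydroarteminorin C (mixture of diastereomers) | COc1cc2CC(C3Cc4cc(OCc5ccccc5)c(OCc5ccccc5)cc4OC3=O)C(=O)Oc2c(OC)c1OCc1ccccc1
A6 | alternative 3 | methyl (2Z,4E)-2-[6,7-bis(benzyloxy)-2-oxo-2H-chromen-3-yl]-5-(1,2,3-trimethoxy-4-oxocyclobut-2-en-1-yl)penta-2,4-dienoate (racemic) | COC1=C(OC)C(OC)(/C=C/C=C(\C(=O)OC)c2cc3cc(OCc4ccccc4)c(OCc4ccccc4)cc3oc2=O)C1=O
A7 | alternative 3 | 7-O-methyl-6',7'-di-O-benzyl arteminorin C | COc1cc2cc(-c3cc4cc(OCc5ccccc5)c(OCc5ccccc5)cc4oc3=O)c(=O)oc2c(OC)c1OC
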